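**Retrosynthetic overview**
1. Target 21 ⇒ C2 hydroxylation of 19 ⇒ Diels–Alder union (ring C and the spiro centre) of trienone 18 (diene C14=C10–C1=C2) with the exocyclic enone of monomer 16; 18 is made from 16, so one monomer serves both halves.
2. 16 ⇒ triene lactone 14 by allylic oxidation at C3.
3. 14 ⇒ aldehyde/allylic bromide 12: ring B (cycloheptane) and the cis-fused α-methylene lactone close together in one chromium-mediated allylation–lactonisation; 12 comes from enal 11 by light-driven deconjugation.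
4. 11 ⇒ (R)-limonene: ozonolysis/aldol ring contraction gives ring A; the side chain comes from C10 lithiation/ethylene oxide and a Morita–Baylis–Hillman/bromination sequence.
5. Ring order: ring A → ring B + lactone (one operation) → ring C (Diels–Alder).

Assumption: the SMILES is read literally, so both γ-lactones are cis-fused (6S,7R and 6′S,7′R, H-6/H-7 syn); natural trans-lactone guaianolides therefore do not map onto the target and the monomer is built de novo (guaiane numbering is used for the monomers).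

**Step 1**
Reactants: 1 (R)-(+)-limonene; 2 ethylene oxide
Product: 4 4-[(1R)-4-methylcyclohex-3-en-1-yl]pent-4-en-1-ol, via 10-lithiolimonene 3 (not isolated)
Conditions: n-BuLi, TMEDA, hexane, 25 °C; then 2, THF, −78 → 25 °C; H2O
Reagents that add atoms: none
Why: Allylic lithiation: n-BuLi·TMEDA deprotonates limonene selectively at the isopropenyl methyl group and the 2-substituted allyllithium opens ethylene oxide (either terminus gives the same product), leaving the (R) centre, the future C1, untouched.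

**Step 2**
Reactants: 4 4-[(1R)-4-methylcyclohex-3-en-1-yl]pent-4-en-1-ol
Product: 6 (3R)-3-(5-hydroxypent-1-en-2-yl)-6-oxoheptanal, via secondary ozonide 5 (not isolated)
Conditions: O3 (1.0 equiv), CH2Cl2, −78 °C; then Me2S, −78 → 25 °C
Reagents that add atoms: ozone ([O-][O+]=O)
Why: Ozonolysis: the electron-rich trisubstituted ring alkene reacts much faster with ozone than the 1,1-disubstituted side-chain alkene, and the stereocentre is not involved.

**Step 3**
Reactants: 6 (3R)-3-(5-hydroxypent-1-en-2-yl)-6-oxoheptanal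
Product: 7 (5S)-5-(5-hydroxypent-1-en-2-yl)-2-methylcyclopent-1-ene-1-carbaldehyde
Conditions: piperidine, AcOH (cat.), benzene, 80 °C (−H2O)
Reagents that add atoms: none
Why: Intramolecular aldol condensation: the enamine of the aldehyde attacks the methyl ketone and dehydration gives the cyclopentene carbaldehyde (ring A), the stereocentre keeping its geometry (descriptor changes by priority only).

**Step 4**
Reactants: 7 (5S)-5-(5-hydroxypent-1-en-2-yl)-2-methylcyclopent-1-ene-1-carbaldehyde
Product: 8 (5S)-2-methyl-5-(5-oxopent-1-en-2-yl)cyclopent-1-ene-1-carbaldehyde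
Conditions: Dess–Martin periodinane, NaHCO3, CH2Cl2, 0 → 25 °C
Reagents that add atoms: none
Why: Dess–Martin oxidation of the primary alcohol to the aldehyde; the conjugated ring aldehyde and both alkenes are inert.

**Step 5**
Reactants: 8 (5S)-2-methyl-5-(5-oxopent-1-en-2-yl)cyclopent-1-ene-1-carbaldehyde; 9 methyl acrylate
Product: 10 methyl 6-[(1S)-2-formyl-3-methylcyclopent-2-en-1-yl]-3-hydroxy-2-methylidenehept-6-enoate (both C3 epimers)
Conditions: 9 (5 equiv), DABCO (0.5 equiv), MeOH (cat.), 25 °C
Reagents that add atoms: none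
Why: Morita–Baylis–Hillman reaction: only the unhindered aliphatic aldehyde reacts, the tetrasubstituted conjugated ring aldehyde being inert; the new carbinol centre is removed in step 6.

**Step 6**
Reactants: 10 methyl 6-[(1S)-2-formyl-3-methylcyclopent-2-en-1-yl]-3-hydroxy-2-methylidenehept-6-enoate
Product: 11 methyl (2Z)-2-(bromomethyl)-6-[(1S)-2-formyl-3-methylcyclopent-2-en-1-yl]hepta-2,6-dienoate
Conditions: NBS, Me2S, CH2Cl2, 0 → 25 °C
Reagents that add atoms: N-bromosuccinimide (O=C1CCC(=O)N1Br)
Why: SN2′ bromination of the Baylis–Hillman alcohol with the Me2S–NBS reagent gives the rearranged primary allylic bromide as the thermodynamic Z isomer (chain trans to the ester).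

**Step 7**
Reactants: 11 methyl (2Z)-2-(bromomethyl)-6-[(1S)-2-formyl-3-methylcyclopent-2-en-1-yl]hepta-2,6-dienoate
Product: 14 (1R,5R,6S,7R)-guaia-4(15),10(14),11(13)-trien-12,6-olide (7-epi-dehydrocostus lactone), via deconjugated cis-aldehyde 12 (not isolated), via seco hydroxy ester 13 (not isolated)
Conditions: hν (365 nm), 2,6-lutidine (0.1 equiv), CH2Cl2, 0 °C; then slow addition to CrCl2 (4 equiv), THF, 25 °C (5 mM); 1 M HCl
Reagents that add atoms: none
Why: Proposed new method: n→π* excitation lets the formyl oxygen abstract a hydrogen from the cis γ-methyl group (photoenolisation, the known basis of photodeconjugation of α,β-unsaturated carbonyl compounds), ketonisation protonates C5 anti to the C1 side chain to give the contra-thermodynamic cis β,γ-unsaturated aldehyde 12, and CrCl2 then converts the allylic bromide into a 2-(alkoxycarbonyl)allylchromium that adds to this aldehyde through a chair transition state (intramolecular Nozaki–Hiyama–Kishi allylation, closest precedent the Semmelhack metal-promoted cyclisation–lactonisation of ω-formyl 2-(bromomethyl)acrylates), closing the cycloheptane and, by lactonisation of 13, the cis-fused lactone on the face opposite ring A with the chromium-bound oxygen turned away from the C4 methylene, which sets C5, C6 and C7.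

**Step 8**
Reactants: 14 (1R,5R,6S,7R)-guaia-4(15),10(14),11(13)-trien-12,6-olide
Product: 15 (1R,5R,6S,7R)-3-hydroxyguaia-4(15),10(14),11(13)-trien-12,6-olide (C3 epimers)
Conditions: SeO2 (0.5 equiv), t-BuOOH (2 equiv), CH2Cl2, 25 °C
Reagents that add atoms: selenium dioxide (O=[Se]=O, oxygen carrier) and tert-butyl hydroperoxide (CC(C)(C)OO)
Why: Sharpless SeO2/t-BuOOH allylic hydroxylation (ene reaction then [2,3]-shift) attacks the ring A methylene C3 next to C4=C15, as in the dehydrocostus lactone to 3-epizaluzanin C conversion; the new carbinol centre is erased in step 9.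

**Step 9**
Reactants: 15 (1R,5R,6S,7R)-3-hydroxyguaia-4(15),10(14),11(13)-trien-12,6-olide
Product: 16 (1R,5R,6S,7R)-3-oxoguaia-4(15),10(14),11(13)-trien-12,6-olide (7-epi-dehydrozaluzanin C)
Conditions: Dess–Martin periodinane, NaHCO3, CH2Cl2, 0 °C
Reagents that add atoms: none
Why: Dess–Martin oxidation of the allylic alcohol gives the exocyclic enone under buffered conditions that do not isomerise the methylene groups.

**Step 10**
Reactants: 16 (1R,5R,6S,7R)-3-oxoguaia-4(15),10(14),11(13)-trien-12,6-olide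
Product: 17 (1S,5R,6S,7R)-3-(trimethylsilyloxy)guaia-2,4(15),10(14),11(13)-tetraen-12,6-olide
Conditions: Me3SiOTf, Et3N, CH2Cl2, −78 → 0 °C
Reagents that add atoms: trimethylsilyl trifluoromethanesulfonate (C[Si](C)(C)OS(=O)(=O)C(F)(F)F)
Why: Silyl enol ether formation by soft enolisation can only go towards C2 because C4 is sp2, and no stereocentre is touched (the C1 descriptor changes by priority only).

**Step 11**
Reactants: 17 (1S,5R,6S,7R)-3-(trimethylsilyloxy)guaia-2,4(15),10(14),11(13)-tetraen-12,6-olide; 16 (1R,5R,6S,7R)-3-oxoguaia-4(15),10(14),11(13)-trien-12,6-olide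
Product: 19 2-deoxy-21 (Diels–Alder adduct with H at C2, 2R, all other centres as in 21), via trienone 18 (not isolated)
Conditions: Pd(OAc)2 (1.05 equiv), MeCN, 25 °C; then 16 (2 equiv), 50 °C
Reagents that add atoms: none
Why: Saegusa–Ito dehydrogenation gives the s-cis-locked diene of 18, whose Diels–Alder reaction with the exocyclic enone of 16 is ortho-regioselective (C2–C4′ and C14–C15′ bonds) and takes place on the β-face of the diene (anti to its α-disposed cis-lactone) and on the convex α-face of the cis-fused hydroazulenone of 16, which sets C2 and the spiro carbon C4′.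

**Step 12**
Reactants: 19 2-deoxy-21
Product: 21 target CNP0269880.1 (2S,5R,6S,7R,1′R,4′R,5′R,6′S,7′R), via potassium dienolate 20 (not isolated)
Conditions: KN(SiMe3)2 (1.0 equiv), THF, −78 → −40 °C; 2-(phenylsulfonyl)-3-phenyloxaziridine, −78 °C; H2O
Reagents that add atoms: 2-(phenylsulfonyl)-3-phenyloxaziridine (O=S(=O)(N1OC1c1ccccc1)c1ccccc1)
Why: Enolate α-hydroxylation: C2–H, α to the ketone and allylic to C1=C10, is the most acidic proton, and the Davis oxaziridine attacks the α-carbon of the dienolate from the α-face, opposite the C14–C15′ bridge and the spiro ring that the cycloaddition placed on the β-side, giving the (2S) tertiary alcohol.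

**Compound list**
1 | (R)-(+)-limonene | CC1=CC[C@@H](CC1)C(C)=C | starting material
2 | ethylene oxide | C1CO1 | starting material
3 | 10-lithiolimonene, [2-[(1R)-4-methylcyclohex-3-en-1-yl]prop-2-en-1-yl]lithium | CC1=CC[C@@H](CC1)C(=C)C[Li] | intermediate
4 | 4-[(1R)-4-methylcyclohex-3-en-1-yl]pent-4-en-1-ol | CC1=CC[C@@H](CC1)C(=C)CCCO | intermediate
5 | secondary ozonide (1,2,4-trioxolane across the ring alkene) of 4 | CC12CC[C@H](CC(O1)OO2)C(=C)CCCO | intermediate
6 | (3R)-3-(5-hydroxypent-1-en-2-yl)-6-oxoheptanal | CC(=O)CC[C@H](CC=O)C(=C)CCCO | intermediate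
7 | (5S)-5-(5-hydroxypent-1-en-2-yl)-2-methylcyclopent-1-ene-1-carbaldehyde | O=CC1=C(C)CC[C@H]1C(=C)CCCO | intermediate
8 | (5S)-2-methyl-5-(5-oxopent-1-en-2-yl)cyclopent-1-ene-1-carbaldehyde | O=CC1=C(C)CC[C@H]1C(=C)CCC=O | intermediate
9 | methyl acrylate | C=CC(=O)OC | starting material
10 | methyl 6-[(1S)-2-formyl-3-methylcyclopent-2-en-1-yl]-3-hydroxy-2-methylidenehept-6-enoate (C3 epimers) | O=CC1=C(C)CC[C@H]1C(=C)CCC(O)C(=C)C(=O)OC | intermediate
11 | methyl (2Z)-2-(bromomethyl)-6-[(1S)-2-formyl-3-methylcyclopent-2-en-1-yl]hepta-2,6-dienoate | O=CC1=C(C)CC[C@H]1C(=C)CC/C=C(\CBr)C(=O)OC | intermediate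
12 | methyl (2Z)-2-(bromomethyl)-6-[(1R,2R)-2-formyl-3-methylidenecyclopentyl]hepta-2,6-dienoate (formyl and side chain cis) | O=C[C@H]1C(=C)CC[C@H]1C(=C)CC/C=C(\CBr)C(=O)OC | intermediate
13 | methyl (1R,5R,6S,7R)-6-hydroxyguaia-4(15),10(14),11(13)-trien-12-oate (cis-fused hydroazulene, 6-OH and C7 acrylate cis) | C=C1CC[C@H]2C(=C)CC[C@H](C(=C)C(=O)OC)[C@H](O)[C@H]21 | intermediate
14 | (1R,5R,6S,7R)-guaia-4(15),10(14),11(13)-trien-12,6-olide (7-epi-dehydrocostus lactone; H-1/H-5 cis, lactone cis-fused and anti to ring A) | C=C1CC[C@H]2C(=C)CC[C@@H]3C(=C)C(=O)O[C@@H]3[C@H]21 | intermediate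
15 | (1R,5R,6S,7R)-3-hydroxyguaia-4(15),10(14),11(13)-trien-12,6-olide (C3 epimers) | C=C1C(O)C[C@H]2C(=C)CC[C@@H]3C(=C)C(=O)O[C@@H]3[C@H]21 | intermediate
16 | (1R,5R,6S,7R)-3-oxoguaia-4(15),10(14),11(13)-trien-12,6-olide (7-epi-dehydrozaluzanin C) | C=C1C(=O)C[C@H]2C(=C)CC[C@@H]3C(=C)C(=O)O[C@@H]3[C@H]21 | intermediate
17 | (1S,5R,6S,7R)-3-(trimethylsilyloxy)guaia-2,4(15),10(14),11(13)-tetraen-12,6-olide | C=C1C(O[Si](C)(C)C)=C[C@H]2C(=C)CC[C@@H]3C(=C)C(=O)O[C@@H]3[C@H]21 | intermediate
18 | (5R,6S,7R)-3-oxoguaia-1,4(15),10(14),11(13)-tetraen-12,6-olide | C=C1C(=O)C=C2C(=C)CC[C@@H]3C(=C)C(=O)O[C@@H]3[C@H]21 | intermediate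
19 | 2-deoxy-21: Diels–Alder adduct of 18 and 16 (C2–C4′ and C14–C15′ bonds, C1=C10 alkene, H at C2, 2R) | C=C1C(=O)[C@@H]2C3=C(CC[C@@H]4C(=C)C(=O)O[C@@H]4[C@@H]13)CC[C@]21C(=O)C[C@H]2C(=C)CC[C@@H]3C(=C)C(=O)O[C@@H]3[C@H]21 | intermediate
20 | potassium C3-enolate (C2=C3, conjugated with C1=C10) of 19 | C=C1C([O-])=C2C3=C(CC[C@@H]4C(=C)C(=O)O[C@@H]4[C@@H]13)CC[C@]21C(=O)C[C@H]2C(=C)CC[C@@H]3C(=C)C(=O)O[C@@H]3[C@H]21.[K+] | intermediate
21 | CNP0269880.1, (2S,5R,6S,7R,1′R,4′R,5′R,6′S,7′R)-2-hydroxy spiro dimer | C=C1C(=O)[C@]2(O)C3=C(CC[C@@H]4C(=C)C(=O)O[C@@H]4[C@@H]13)CC[C@]21C(=O)C[C@H]2C(=C)CC[C@@H]3C(=C)C(=O)O[C@@H]3[C@H]21 | target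

**Totals**
Total step count: 12. Longest linear sequence: 12 steps (1 → 21; compound 16 enters step 11 both directly and as 17).

**Steps most likely to fail, with fallbacks**

Step 7. The light-driven deconjugation may be incomplete or competed by photocycloaddition, the cis aldehyde may epimerise or reconjugate before it is trapped, and the ring closure may give the wrong C6/C7 pair. The fallback sets out from 7 and comes back at 12. The enal 7 is deprotonated at the cis γ-methyl group with KN(SiMe3)2 (2.2 equiv, THF/HMPA, −78 °C), the dienolate is protonated kinetically at C5 with AcOH at −78 °C and the aldehyde is reduced in the same flask with NaBH4, giving the stable cis-diol 4-[(1R,2R)-2-(hydroxymethyl)-3-methylidenecyclopentyl]pent-4-en-1-ol F1. Aerobic oxidation with Cu(MeCN)4OTf/bipyridine/TEMPO/N-methylimidazole converts only the unhindered primary alcohol, giving 4-[(1R,2R)-2-(hydroxymethyl)-3-methylidenecyclopentyl]pent-4-enal F2. Morita–Baylis–Hillman reaction with 9 gives methyl 3-hydroxy-6-[(1R,2R)-2-(hydroxymethyl)-3-methylidenecyclopentyl]-2-methylidenehept-6-enoate F3, and NBS/Me2S converts only the allylic alcohol, giving methyl (2Z)-2-(bromomethyl)-6-[(1R,2R)-2-(hydroxymethyl)-3-methylidenecyclopentyl]hepta-2,6-dienoate F4. Dess–Martin oxidation of F4 gives 12, which is cyclised at once with CrCl2 as in step 7.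

Step 11. Self-dimerisation of 18 or the wrong facial sense on the cis-lactone dienophile would ruin the cycloaddition. The fallback sets out from 17 and comes back at 21, replacing steps 11 and 12. Rubottom oxidation of 17 (dimethyldioxirane, acetone, −78 °C; citric acid) gives the α-hydroxy ketone (1R,5R,6S,7R)-2-hydroxy-3-oxoguaia-4(15),10(14),11(13)-trien-12,6-olide F5. Dess–Martin oxidation gives the 2,3-dione, which exists as the diosphenol (5R,6S,7R)-2-hydroxy-3-oxoguaia-1,4(15),10(14),11(13)-tetraen-12,6-olide F6. Its 2-hydroxy diene is more electron-rich than 18 and adds to the exocyclic enone of 16 (Diels–Alder, or stepwise vinylogous Michael/aldol with Et3N), so the C2 carbinol is set in the ring-forming event and 21 is obtained directly.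

Step 12. The base may enolise the ring D ketone instead, or the oxidant may attack the β-face. The fallback sets out from 19 and comes back at 21. Thermodynamic soft enolisation with Me3SiOTf (1.1 equiv)/Et3N at −78 °C silylates only the doubly activated C2–H site and gives the 3-(trimethylsilyloxy)-2,3-ene silyl dienol ether of 19 F7. Its electron-rich enol ether double bond is epoxidised with dimethyldioxirane at −78 °C (Rubottom oxidation), and acidic work-up gives 21.

**Further compounds**
F1 | step 7 | 4-[(1R,2R)-2-(hydroxymethyl)-3-methylidenecyclopentyl]pent-4-en-1-ol | OC[C@H]1C(=C)CC[C@H]1C(=C)CCCO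
F2 | step 7 | 4-[(1R,2R)-2-(hydroxymethyl)-3-methylidenecyclopentyl]pent-4-enal | OC[C@H]1C(=C)CC[C@H]1C(=C)CCC=O
F3 | step 7 | methyl 3-hydroxy-6-[(1R,2R)-2-(hydroxymethyl)-3-methylidenecyclopentyl]-2-methylidenehept-6-enoate | OC[C@H]1C(=C)CC[C@H]1C(=C)CCC(O)C(=C)C(=O)OC
F4 | step 7 | methyl (2Z)-2-(bromomethyl)-6-[(1R,2R)-2-(hydroxymethyl)-3-methylidenecyclopentyl]hepta-2,6-dienoate | OC[C@H]1C(=C)CC[C@H]1C(=C)CC/C=C(\CBr)C(=O)OC
F5 | step 11 | (1R,5R,6S,7R)-2-hydroxy-3-oxoguaia-4(15),10(14),11(13)-trien-12,6-olide (C2 epimers) | C=C1C(=O)C(O)[C@H]2C(=C)CC[C@@H]3C(=C)C(=O)O[C@@H]3[C@H]21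
F6 | step 11 | (5R,6S,7R)-2-hydroxy-3-oxoguaia-1,4(15),10(14),11(13)-tetraen-12,6-olide (diosphenol) | C=C1C(=O)C(O)=C2C(=C)CC[C@@H]3C(=C)C(=O)O[C@@H]3[C@H]21
F7 | step 12 | 3-(trimethylsilyloxy)-2,3-ene silyl dienol ether of 19 | C=C1C(O[Si](C)(C)C)=C2C3=C(CC[C@@H]4C(=C)C(=O)O[C@@H]4[C@@H]13)CC[C@]21C(=O)C[C@H]2C(=C)CC[C@@H]3C(=C)C(=O)O[C@@H]3[C@H]21
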